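**Remark (assumption on the chemistry):** the configuration is read from the SMILES as (4S,5R,6S,7S,9S,10R). The C10 methyl (C20), the C19 carboxyl and the 6-benzoate lie on the β-face; the 7-hydroxyl and the C9 side chain lie on the α-face (a 9-epi-labdane). Labdane numbering is used for all intermediates: C1–C10 decalin, C11–C16 side chain, C17 exocyclic methylene, C18 methyl on C4, C19 carboxyl, C20 methyl on C10.

## Retrosynthetic overview

1. Target ⇐ desilylation ⇐ O6-benzoylation of a 6β-hydroxy-19-carboxylate ⇐ saponification of a 19,6β-lactone; the C18 methyl comes from reductive methylation of that lactone.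
2. Key disconnection: rings A and B are formed together by an intramolecular Diels–Alder reaction. The diene is C2=C3–C4=C5 of an α-vinylbutenolide, the dienophile is the isopropenyl group C1=C10(C20), and the new bonds are C1–C2 and C5–C10.
3. Enabling feature: the β-face syn-axial pair of the C19 carboxyl on C4 (ring A) and the oxygen on C6 (ring B) can be joined as a five-membered lactone C19–O–C6–C5–C4. In the open-chain precursor this lactone is the butenolide that activates the diene, fixes the face at C5 and forces the trans ring fusion.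
4. The cyclisation precursor comes from a vinylogous Mukaiyama aldol (C6–C7) of 3-bromo-2-silyloxyfuran with an α-methylene aldehyde, then a Stille vinylation (C3–C4).
5. C9 with C1, C10, C20, C7, C8, C11–C13 and C16 comes from (R)-limonene oxide by ring cleavage; C14–C15 by Horner–Wadsworth–Emmons olefination and reduction. Ring order: lactone (preformed butenolide) first, then rings A and B in one step.

Key step: step 12

## Route

Step 1
Reactants: 1 (4R)-limonene 1,2-oxide (cis/trans mixture)
Product: 3 (3R)-6-oxo-3-(prop-1-en-2-yl)heptanal, via limonene-1,2-diol 2 (not isolated)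
Conditions: H5IO6, THF/H2O, 0 °C → rt
Reagents that add atoms: water (O)
Why: Acid-mediated epoxide hydrolysis followed by periodate glycol cleavage (Malaprade reaction) opens the ring between the two oxygenated carbons, both epoxide diastereomers converge on one product, and the isopropenyl-bearing stereocentre (later C9) is not touched.

Step 2
Reactants: 3 (3R)-6-oxo-3-(prop-1-en-2-yl)heptanal
Product: 4 (5R)-7,7-dimethoxy-5-(prop-1-en-2-yl)heptan-2-one
Conditions: HC(OMe)3, CeCl3·7H2O (cat.), MeOH, 0 °C → rt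
Reagents that add atoms: trimethyl orthoformate (COC(OC)OC)
Why: Chemoselective acetalisation, since under CeCl3 catalysis in methanol an aldehyde forms its dimethyl acetal far faster than a methyl ketone.

Step 3
Reactants: 4 (5R)-7,7-dimethoxy-5-(prop-1-en-2-yl)heptan-2-one
Product: 5 ethyl (2E,6R)-8,8-dimethoxy-3-methyl-6-(prop-1-en-2-yl)oct-2-enoate
Conditions: (EtO)2P(O)CH2CO2Et, NaH, THF, 0 → 50 °C
Reagents that add atoms: triethyl phosphonoacetate (CCOC(=O)CP(=O)(OCC)OCC)
Why: Horner–Wadsworth–Emmons olefination of the methyl ketone should favour the E-trisubstituted enoate (ester trans to the longer chain), and any Z isomer is removed by chromatography here or after step 4.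

Step 4
Reactants: 5 ethyl (2E,6R)-8,8-dimethoxy-3-methyl-6-(prop-1-en-2-yl)oct-2-enoate
Product: 6 (2E,6R)-8,8-dimethoxy-3-methyl-6-(prop-1-en-2-yl)oct-2-en-1-ol
Conditions: i-Bu2AlH, CH2Cl2, −78 °C; aq. KNaC4H4O6
Reagents that add atoms: none
Why: 1,2-Reduction of the enoate by the aluminium hydride gives the allylic alcohol (C15) without touching the acetal or the alkene geometry.

Step 5
Reactants: 6 (2E,6R)-8,8-dimethoxy-3-methyl-6-(prop-1-en-2-yl)oct-2-en-1-ol
Product: 7 (2E,6R)-8,8-dimethoxy-3-methyl-6-(prop-1-en-2-yl)-1-(triisopropylsilyloxy)oct-2-ene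
Conditions: i-Pr3SiCl, imidazole, DMF, rt
Reagents that add atoms: triisopropylsilyl chloride (CC(C)[Si](Cl)(C(C)C)C(C)C)
Why: Standard silylation of a primary alcohol, with the triisopropylsilyl group chosen because it survives the later acid, hot hydroxide and hydride steps.

Step 6
Reactants: 7 (2E,6R)-8,8-dimethoxy-3-methyl-6-(prop-1-en-2-yl)-1-(triisopropylsilyloxy)oct-2-ene
Product: 8 (3R,6E)-6-methyl-3-(prop-1-en-2-yl)-8-(triisopropylsilyloxy)oct-6-enal
Conditions: PPTS (cat.), acetone/H2O, 45 °C
Reagents that add atoms: water (O)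
Why: Mild acid-catalysed acetal hydrolysis frees the aldehyde (C7) while the silyl ether and the alkenes are stable to pyridinium tosylate.

Step 7
Reactants: 8 (3R,6E)-6-methyl-3-(prop-1-en-2-yl)-8-(triisopropylsilyloxy)oct-6-enal
Product: 9 (3S,6E)-6-methyl-2-methylidene-3-(prop-1-en-2-yl)-8-(triisopropylsilyloxy)oct-6-enal
Conditions: aq. CH2O, pyrrolidine (cat.), EtCO2H (cat.), i-PrOH, 45 °C
Reagents that add atoms: formaldehyde (C=O)
Why: Organocatalytic α-methylenation of the aldehyde (enamine Mannich condensation with formaldehyde, then elimination) installs C17 on C8; the C9 stereocentre is not enolisable, so only its descriptor changes.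

Step 8
Reactants: 10 3-bromofuran-2(5H)-one
Product: 11 3-bromo-2-(trimethylsilyloxy)furan
Conditions: Me3SiOSO2CF3, Et3N, Et2O, 0 °C
Reagents that add atoms: trimethylsilyl triflate (C[Si](C)(C)OS(=O)(=O)C(F)(F)F)
Why: Soft enolisation of the butenolide at the γ-position gives the aromatic silyl dienol ether (2-silyloxyfuran), which is used without chromatography.

Step 9
Reactants: 9 (3S,6E)-6-methyl-2-methylidene-3-(prop-1-en-2-yl)-8-(triisopropylsilyloxy)oct-6-enal; 11 3-bromo-2-(trimethylsilyloxy)furan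
Product: 13 (5S)-3-bromo-5-[(1S,3S,6E)-1-hydroxy-6-methyl-2-methylidene-3-(prop-1-en-2-yl)-8-(triisopropylsilyloxy)oct-6-en-1-yl]furan-2(5H)-one, via trimethylsilyl ether of the aldol adduct 12 (not isolated)
Conditions: Ti(OiPr)4 (20 mol %), (R)-BINOL (20 mol %), Et2O, −20 °C; then 1 M HCl, THF, 0 °C
Reagents that add atoms: none
Why: Catalytic asymmetric vinylogous Mukaiyama aldol addition, in which the silyloxyfuran attacks the aldehyde carbonyl (1,2) through its γ-carbon to form C6–C7; the open transition state of Lewis-acid vinylogous aldols favours the syn (threo) relation of ring oxygen and hydroxyl, and the tetravalent titanium BINOLate selects the aldehyde face, (R)-BINOL being proposed by analogy with unbranched aldehydes to give C6 (S) and C7 (S).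

Step 10
Reactants: 13 (5S)-3-bromo-5-[(1S,3S,6E)-1-hydroxy-6-methyl-2-methylidene-3-(prop-1-en-2-yl)-8-(triisopropylsilyloxy)oct-6-en-1-yl]furan-2(5H)-one
Product: 14 (5S)-3-bromo-5-[(1S,3S,6E)-1-(tert-butyldimethylsilyloxy)-6-methyl-2-methylidene-3-(prop-1-en-2-yl)-8-(triisopropylsilyloxy)oct-6-en-1-yl]furan-2(5H)-one
Conditions: t-BuMe2SiOSO2CF3, 2,6-lutidine, CH2Cl2, −78 → 0 °C
Reagents that add atoms: tert-butyldimethylsilyl triflate (CC(C)(C)[Si](C)(C)OS(=O)(=O)C(F)(F)F)
Why: Silylation of the hindered secondary allylic alcohol with a silyl triflate and a non-nucleophilic base, mild enough to leave the acidic γ-hydrogen of the butenolide untouched.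

Step 11
Reactants: 14 (5S)-3-bromo-5-[(1S,3S,6E)-1-(tert-butyldimethylsilyloxy)-6-methyl-2-methylidene-3-(prop-1-en-2-yl)-8-(triisopropylsilyloxy)oct-6-en-1-yl]furan-2(5H)-one
Product: 15 (5S)-5-[(1S,3S,6E)-1-(tert-butyldimethylsilyloxy)-6-methyl-2-methylidene-3-(prop-1-en-2-yl)-8-(triisopropylsilyloxy)oct-6-en-1-yl]-3-ethenylfuran-2(5H)-one
Conditions: Bu3SnCH=CH2, Pd2(dba)3 (cat.), AsPh3 (cat.), CuI (cat.), NMP, rt, dark
Reagents that add atoms: tributyl(vinyl)stannane (C=C[Sn](CCCC)(CCCC)CCCC)
Why: Stille cross-coupling (oxidative addition of zerovalent palladium into the α-bromobutenolide C–Br bond, transmetallation, reductive elimination) attaches C2=C3 to C4 under neutral conditions; the diene is purified quickly and used at once.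

Step 12
Reactants: 15 (5S)-5-[(1S,3S,6E)-1-(tert-butyldimethylsilyloxy)-6-methyl-2-methylidene-3-(prop-1-en-2-yl)-8-(triisopropylsilyloxy)oct-6-en-1-yl]-3-ethenylfuran-2(5H)-one
Product: 16 (5R,6S,7S,9S,10R)-7-(tert-butyldimethylsilyloxy)-15-(triisopropylsilyloxy)-18-norlabda-3,8(17),13E-trien-19,6-olide
Conditions: toluene (0.005 M), BHT (cat.), 150 °C, sealed tube, degassed
Reagents that add atoms: none
Why: A thermal, concerted but asynchronous intramolecular [4+2] cycloaddition (type-one intramolecular Diels–Alder reaction of a 1,7,9-decatriene) joins the 2-acyl diene C2=C3–C4=C5 of the vinylbutenolide to the isopropenyl alkene C1=C10; the closest known reaction type is the intramolecular Diels–Alder reaction of trienes whose diene carries an ester or lactone carbonyl as a steric directing group, giving trans-fused octalins with an angular methyl group. Ring A closes as the cyclohexene of the cycloaddition through C1–C2 and C5–C10 (suprafacial on both partners), and ring B closes through the same C5–C10 bond as a six-membered chair-like tether ring C5–C6–C7–C8–C9–C10. C5 is controlled by C6: the butenolide is planar and the alkene, tethered through C7, can reach C5 only on the face that carries C7, so H5 ends cis to H6 (5R). C10 is controlled by the lactone carbonyl on C4, held in the diene plane with O6: a cis-fused transition state would need C7 eclipsed with that substituent (adjacent ring-B torsions of the same sign, a twist-boat tether), so the chair (anti) transition state with the methyl group under the diene is followed and C20 ends anti to H5 (10R), with the C7 silyloxy group and the C9 chain axial as in the target. The step needs trans over cis fusion and cycloaddition over ene reaction of the isopropenyl group or diene dimerisation; the first is secured by the butenolide, the second by high dilution, exclusion of oxygen and the radical inhibitor.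

Step 13
Reactants: 16 (5R,6S,7S,9S,10R)-7-(tert-butyldimethylsilyloxy)-15-(triisopropylsilyloxy)-18-norlabda-3,8(17),13E-trien-19,6-olide
Product: 18 (4S,5R,6S,7S,9S,10R)-7-(tert-butyldimethylsilyloxy)-15-(triisopropylsilyloxy)labda-8(17),13E-dien-19,6-olide, via lithium lactone enolate 17 (not isolated)
Conditions: LiBH(s-Bu)3, THF, −78 °C; then MeI, HMPA, −78 → 0 °C
Reagents that add atoms: iodomethane (CI)
Why: Reductive alkylation, in which conjugate (1,4) hydride addition to the α-alkylidene lactone gives the lactone enolate that is C-methylated in the same flask; the methyl group enters from the α-face because C19 is held on the β-face by the lactone bridge to O6 and that face is also shielded by the axial C20 methyl, which sets C4 (S).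

Step 14
Reactants: 18 (4S,5R,6S,7S,9S,10R)-7-(tert-butyldimethylsilyloxy)-15-(triisopropylsilyloxy)labda-8(17),13E-dien-19,6-olide
Product: 19 potassium (4S,5R,6S,7S,9S,10R)-7-(tert-butyldimethylsilyloxy)-6-hydroxy-15-(triisopropylsilyloxy)labda-8(17),13E-dien-19-oate
Conditions: KOH (1.05 equiv), EtOH/H2O, 80 °C; evaporation, azeotropic drying (toluene)
Reagents that add atoms: potassium hydroxide ([K+].[OH-])
Why: Saponification of the hindered γ-lactone by acyl–oxygen cleavage keeps the configuration at C6, both silyl ethers are stable to hydroxide, and the product is kept as its potassium salt because the free 6β-hydroxy acid would relactonise.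

Step 15
Reactants: 19 potassium (4S,5R,6S,7S,9S,10R)-7-(tert-butyldimethylsilyloxy)-6-hydroxy-15-(triisopropylsilyloxy)labda-8(17),13E-dien-19-oate
Product: 21 (4S,5R,6S,7S,9S,10R)-6-(benzoyloxy)-7-(tert-butyldimethylsilyloxy)-15-(triisopropylsilyloxy)labda-8(17),13E-dien-19-oic acid, via dipotassium alkoxide carboxylate 20 (not isolated)
Conditions: KN(SiMe3)2 (1.1 equiv), THF, −78 °C; N-benzoylimidazole, −78 → 0 °C; then cold 0.5 M HCl
Reagents that add atoms: N-benzoylimidazole (O=C(c1ccccc1)n1ccnc1)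
Why: O-Acylation of a potassium alkoxide by an acyl imidazole, in which the alkoxide and not the carboxylate is the nucleophile toward this mild acyl donor, C19 is never activated so the lactone cannot re-form, and the trans-diaxial 7-silyloxy group cannot migrate; cold protonation then gives the free acid.

Step 16
Reactants: 21 (4S,5R,6S,7S,9S,10R)-6-(benzoyloxy)-7-(tert-butyldimethylsilyloxy)-15-(triisopropylsilyloxy)labda-8(17),13E-dien-19-oic acid
Product: 22 (4S,5R,6S,7S,9S,10R)-6-(benzoyloxy)-7,15-dihydroxylabda-8(17),13E-dien-19-oic acid (CNP0149011.1)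
Conditions: HF·pyridine, pyridine, THF, 0 °C → rt
Reagents that add atoms: none
Why: Fluoride-mediated cleavage of both silyl ethers under buffered, non-basic conditions leaves the benzoate in place, since acyl migration from O6 to the trans-diaxial O7 is geometrically impossible.

## Compound list

1 | (4R)-limonene 1,2-oxide (cis/trans mixture) | CC12CC[C@@H](C(C)=C)CC1O2 | starting material
2 | (4R)-1-methyl-4-(prop-1-en-2-yl)cyclohexane-1,2-diol | CC1(O)CC[C@@H](C(C)=C)CC1O | intermediate
3 | (3R)-6-oxo-3-(prop-1-en-2-yl)heptanal | CC(=O)CC[C@H](CC=O)C(C)=C | intermediate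
4 | (5R)-7,7-dimethoxy-5-(prop-1-en-2-yl)heptan-2-one | CC(=O)CC[C@H](CC(OC)OC)C(C)=C | intermediate
5 | ethyl (2E,6R)-8,8-dimethoxy-3-methyl-6-(prop-1-en-2-yl)oct-2-enoate | CCOC(=O)/C=C(C)/CC[C@H](CC(OC)OC)C(C)=C | intermediate
6 | (2E,6R)-8,8-dimethoxy-3-methyl-6-(prop-1-en-2-yl)oct-2-en-1-ol | OC/C=C(C)/CC[C@H](CC(OC)OC)C(C)=C | intermediate
7 | (2E,6R)-8,8-dimethoxy-3-methyl-6-(prop-1-en-2-yl)-1-(triisopropylsilyloxy)oct-2-ene | CC(C)[Si](OC/C=C(C)/CC[C@H](CC(OC)OC)C(C)=C)(C(C)C)C(C)C | intermediate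
8 | (3R,6E)-6-methyl-3-(prop-1-en-2-yl)-8-(triisopropylsilyloxy)oct-6-enal | CC(C)[Si](OC/C=C(C)/CC[C@H](CC=O)C(C)=C)(C(C)C)C(C)C | intermediate
9 | (3S,6E)-6-methyl-2-methylidene-3-(prop-1-en-2-yl)-8-(triisopropylsilyloxy)oct-6-enal | CC(C)[Si](OC/C=C(C)/CC[C@H](C(=C)C=O)C(C)=C)(C(C)C)C(C)C | intermediate
10 | 3-bromofuran-2(5H)-one | O=C1OCC=C1Br | starting material
11 | 3-bromo-2-(trimethylsilyloxy)furan | C[Si](C)(C)Oc1occc1Br | intermediate
12 | trimethylsilyl ether of aldol adduct 13 | BrC1=C[C@H](OC1=O)[C@@H](O[Si](C)(C)C)C(=C)[C@@H](CC/C(C)=C/CO[Si](C(C)C)(C(C)C)C(C)C)C(C)=C | intermediate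
13 | (5S)-3-bromo-5-[(1S,3S,6E)-1-hydroxy-6-methyl-2-methylidene-3-(prop-1-en-2-yl)-8-(triisopropylsilyloxy)oct-6-en-1-yl]furan-2(5H)-one | BrC1=C[C@H](OC1=O)[C@@H](O)C(=C)[C@@H](CC/C(C)=C/CO[Si](C(C)C)(C(C)C)C(C)C)C(C)=C | intermediate
14 | tert-butyldimethylsilyl ether of 13 | BrC1=C[C@H](OC1=O)[C@@H](O[Si](C)(C)C(C)(C)C)C(=C)[C@@H](CC/C(C)=C/CO[Si](C(C)C)(C(C)C)C(C)C)C(C)=C | intermediate
15 | (5S)-5-[(1S,3S,6E)-1-(tert-butyldimethylsilyloxy)-6-methyl-2-methylidene-3-(prop-1-en-2-yl)-8-(triisopropylsilyloxy)oct-6-en-1-yl]-3-ethenylfuran-2(5H)-one | C=CC1=C[C@H](OC1=O)[C@@H](O[Si](C)(C)C(C)(C)C)C(=C)[C@@H](CC/C(C)=C/CO[Si](C(C)C)(C(C)C)C(C)C)C(C)=C | intermediate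
16 | (5R,6S,7S,9S,10R)-7-(tert-butyldimethylsilyloxy)-15-(triisopropylsilyloxy)-18-norlabda-3,8(17),13E-trien-19,6-olide | C=C1[C@@H](CC/C(C)=C/CO[Si](C(C)C)(C(C)C)C(C)C)[C@@]2(C)CCC=C3[C@@H]2[C@H](OC3=O)[C@H]1O[Si](C)(C)C(C)(C)C | intermediate
17 | lithium enolate of the 19,6-lactone (C4=C19) | C=C1[C@@H](CC/C(C)=C/CO[Si](C(C)C)(C(C)C)C(C)C)[C@@]2(C)CCCC=3[C@@H]2[C@H](OC=3[O-])[C@H]1O[Si](C)(C)C(C)(C)C.[Li+] | intermediate
18 | (4S,5R,6S,7S,9S,10R)-7-(tert-butyldimethylsilyloxy)-15-(triisopropylsilyloxy)labda-8(17),13E-dien-19,6-olide | C=C1[C@@H](CC/C(C)=C/CO[Si](C(C)C)(C(C)C)C(C)C)[C@@]2(C)CCC[C@@]3(C)[C@@H]2[C@H](OC3=O)[C@H]1O[Si](C)(C)C(C)(C)C | intermediate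
19 | potassium (4S,5R,6S,7S,9S,10R)-7-(tert-butyldimethylsilyloxy)-6-hydroxy-15-(triisopropylsilyloxy)labda-8(17),13E-dien-19-oate | C=C1[C@@H](CC/C(C)=C/CO[Si](C(C)C)(C(C)C)C(C)C)[C@@]2(C)CCC[C@](C)(C(=O)[O-])[C@@H]2[C@H](O)[C@H]1O[Si](C)(C)C(C)(C)C.[K+] | intermediate
20 | dipotassium 6-alkoxide 19-carboxylate of 19 | C=C1[C@@H](CC/C(C)=C/CO[Si](C(C)C)(C(C)C)C(C)C)[C@@]2(C)CCC[C@](C)(C(=O)[O-])[C@@H]2[C@H]([O-])[C@H]1O[Si](C)(C)C(C)(C)C.[K+].[K+] | intermediate
21 | (4S,5R,6S,7S,9S,10R)-6-(benzoyloxy)-7-(tert-butyldimethylsilyloxy)-15-(triisopropylsilyloxy)labda-8(17),13E-dien-19-oic acid | C=C1[C@@H](CC/C(C)=C/CO[Si](C(C)C)(C(C)C)C(C)C)[C@@]2(C)CCC[C@](C)(C(=O)O)[C@@H]2[C@H](OC(=O)c2ccccc2)[C@H]1O[Si](C)(C)C(C)(C)C | intermediate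
22 | (4S,5R,6S,7S,9S,10R)-6-(benzoyloxy)-7,15-dihydroxylabda-8(17),13E-dien-19-oic acid (CNP0149011.1) | C=C1[C@@H](CC/C(C)=C/CO)[C@@]2(C)CCC[C@](C)(C(=O)O)[C@@H]2[C@H](OC(=O)c2ccccc2)[C@H]1O | target

## Step count and risks

Total step count: 16. Longest linear sequence: 15 steps (steps 1–7 and 9–16); step 8 is a one-step side branch.

**Step 12 (key cycloaddition).** The chair transition state carries the C7 silyloxy group and the C9 chain syn-diaxial, so the cyclisation may be slow. An ene reaction of the isopropenyl group, diene dimerisation or leakage into a twist-boat cis-fused pathway could then compete.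

**Step 15 (benzoylation).** Relactonisation may compete with O-benzoylation of the hindered axial alkoxide: if the carboxylate is acylated first, the resulting mixed anhydride closes to the 19,6-lactone with loss of benzoate.
Fallback: C19 is taken to the alcohol level so that no acyl acceptor is present during benzoylation, and is re-oxidised afterwards. It sets out from 18.
- LiAlH4 in THF at 0 °C would reduce the lactone to the 6β,19-diol F1.
- Et3SiCl and imidazole would silylate the primary C19 hydroxyl selectively to give the 19-triethylsilyl ether F2.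
- Benzoyl chloride, DMAP and pyridine at 50 °C would give the 6β-benzoate F3.
- PPTS in MeOH would remove the primary triethylsilyl group to give the 19-alcohol F4.
- Dess–Martin periodinane would give the 19-aldehyde F5.
- NaClO2, NaH2PO4 and 2-methylbut-2-ene in t-BuOH/H2O (Pinnick oxidation) would bring the sequence back to 21.

**Step 9 (vinylogous aldol).** With the α-branched enal and the brominated furan, the titanium-catalysed addition may show poor simple diastereoselectivity (anti instead of syn) or low facial selectivity.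
Fallback: the anti adduct is made on purpose and C7 is corrected by inversion. It sets out from 9 and 10.
- An anti-selective direct vinylogous aldol addition under a chiral tertiary amine–thiourea catalyst would give the anti adduct (5S,1′R) F6.
- Mitsunobu inversion with chloroacetic acid, PPh3 and DIAD in toluene would give the (1′S)-chloroacetate F7.
- Thiourea and NaHCO3 in EtOH would cleave the chloroacetate under near-neutral conditions and bring the sequence back to 13.

## Further compounds

F1 | step 15 | (4S,5R,6S,7S,9S,10R)-7-(tert-butyldimethylsilyloxy)-15-(triisopropylsilyloxy)labda-8(17),13E-diene-6,19-diol | C=C1[C@@H](CC/C(C)=C/CO[Si](C(C)C)(C(C)C)C(C)C)[C@@]2(C)CCC[C@](C)(CO)[C@@H]2[C@H](O)[C@H]1O[Si](C)(C)C(C)(C)C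
F2 | step 15 | 19-triethylsilyl ether of F1 | C=C1[C@@H](CC/C(C)=C/CO[Si](C(C)C)(C(C)C)C(C)C)[C@@]2(C)CCC[C@](C)(CO[Si](CC)(CC)CC)[C@@H]2[C@H](O)[C@H]1O[Si](C)(C)C(C)(C)C
F3 | step 15 | 6-benzoate of F2 | C=C1[C@@H](CC/C(C)=C/CO[Si](C(C)C)(C(C)C)C(C)C)[C@@]2(C)CCC[C@](C)(CO[Si](CC)(CC)CC)[C@@H]2[C@H](OC(=O)c2ccccc2)[C@H]1O[Si](C)(C)C(C)(C)C
F4 | step 15 | (4S,5R,6S,7S,9S,10R)-6-(benzoyloxy)-7-(tert-butyldimethylsilyloxy)-15-(triisopropylsilyloxy)labda-8(17),13E-dien-19-ol | C=C1[C@@H](CC/C(C)=C/CO[Si](C(C)C)(C(C)C)C(C)C)[C@@]2(C)CCC[C@](C)(CO)[C@@H]2[C@H](OC(=O)c2ccccc2)[C@H]1O[Si](C)(C)C(C)(C)C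
F5 | step 15 | (4S,5R,6S,7S,9S,10R)-6-(benzoyloxy)-7-(tert-butyldimethylsilyloxy)-15-(triisopropylsilyloxy)labda-8(17),13E-dien-19-al | C=C1[C@@H](CC/C(C)=C/CO[Si](C(C)C)(C(C)C)C(C)C)[C@@]2(C)CCC[C@](C)(C=O)[C@@H]2[C@H](OC(=O)c2ccccc2)[C@H]1O[Si](C)(C)C(C)(C)C
F6 | step 9 | (5S)-3-bromo-5-[(1R,3S,6E)-1-hydroxy-6-methyl-2-methylidene-3-(prop-1-en-2-yl)-8-(triisopropylsilyloxy)oct-6-en-1-yl]furan-2(5H)-one | BrC1=C[C@H](OC1=O)[C@H](O)C(=C)[C@@H](CC/C(C)=C/CO[Si](C(C)C)(C(C)C)C(C)C)C(C)=C
F7 | step 9 | (1S,3S,6E)-1-[(2S)-4-bromo-5-oxo-2,5-dihydrofuran-2-yl]-6-methyl-2-methylidene-3-(prop-1-en-2-yl)-8-(triisopropylsilyloxy)oct-6-en-1-yl chloroacetate | BrC1=C[C@H](OC1=O)[C@@H](OC(=O)CCl)C(=C)[C@@H](CC/C(C)=C/CO[Si](C(C)C)(C(C)C)C(C)C)C(C)=C
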